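**Retrosynthetic overview**
1. The target is cut at C1′=C2′ (Wittig olefination, then diimide) into a bicyclic C15 phosphonium salt and a finished 1,2-dioxane aldehyde; the acid is unveiled last from Cα–CH2OH.
2. Feature: ring A with its C6 methyl, its C5=C6 alkene and the CMe2 carbon C1 on C8a is the p-menth-1-ene skeleton of (S)-limonene, and C1 is an α-terpinyl cation site beside the tetrasubstituted C2=C3 alkene. Ring B is therefore closed through C1–C2: the C1 cation is captured at C2 by the alkene of an arm on C4a (key step).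
3. The arm is placed on C4a, cis to the C8a substituent, by Eschenmoser–Claisen rearrangement of the limonene-derived (1R,4S)-dienol. Its C2 carries a trimethylsilyl group, so ring closure ends by loss of silicon and the alkene can only appear at C2=C3; an equilibrating acid, which would also move C5=C6, is not needed.
4. Dioxane: C3′–O by perhydrolysis of an (R)-2-methylglycidol-derived epoxide (inversion), C6′–O by intramolecular SN2 of the hydroperoxide on a mesylate (inversion), C6′ and Cα by an Evans syn-aldol.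
5. Rings in order: ring A from the chiral pool, ring B in step 9, the 1,2-dioxane in step 20.

Key step: step 9

Remark: (S)-limonene, (R)-2-methylglycidol and (1-bromovinyl)trimethylsilane are taken as available, the first two in high enantiomeric purity. The bicycle is numbered as a hexahydronaphthalene (C1 = CMe2, C2=C3, C4a/C8a = ring fusion, C5=C6), and the chain as C1′–C6′ with Cα next to the carboxyl group.

**Route**

Step 1
Reactants: 1 (S)-(−)-limonene
Product: 3 (1R,2S,4S)-limonene 1,2-oxide (trans-oxide; epoxide oxygen cis to the isopropenyl group), via bromohydrin 2 (not isolated)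
Conditions: NBS (1.05 equiv), acetone/H2O (4:1), 0 °C; then 6 M aq NaOH, rt
Reagents that add atoms: water, O
Why: Bromohydrin formation followed by intramolecular Williamson closure: the bromonium ions form reversibly on the electron-richer ring alkene, and water opens only the one that allows trans-diaxial, Markovnikov attack at C1, so the C1 oxygen, and after base the epoxide oxygen, lies on the face of the isopropenyl group as a single diastereomer, while C4 (the later C8a) comes unchanged from limonene.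

Step 2
Reactants: 3 (1R,2S,4S)-limonene 1,2-oxide
Product: 6 (1R,4S)-1-methyl-4-(prop-1-en-2-yl)cyclohex-2-en-1-ol, via hydroxy selenide 4 (not isolated), via selenoxide 5 (not isolated)
Conditions: (PhSe)2 (0.55 equiv), NaBH4, EtOH, reflux; then 30% H2O2, THF, 0 °C → rt
Reagents that add atoms: none
Why: Fürst–Plattner trans-diaxial opening puts the selenolate on C2 of the trans-oxide, and selenoxide syn-elimination can only run toward C3 because C1 bears no hydrogen, so the tertiary carbinol keeps its oxygen on the face of the isopropenyl group.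

Step 3
Reactants: 6 (1R,4S)-1-methyl-4-(prop-1-en-2-yl)cyclohex-2-en-1-ol; 7 N,N-dimethylacetamide dimethyl acetal
Product: 9 2-[(1R,6S)-3-methyl-6-(prop-1-en-2-yl)cyclohex-2-en-1-yl]-N,N-dimethylacetamide, via ketene N,O-acetal 8 (not isolated)
Conditions: xylene, 140 °C, MeOH distilled off
Reagents that add atoms: none
Why: Eschenmoser–Claisen rearrangement; the [3,3] shift is suprafacial, so the new C–C bond forms on the ring face that carried the C–O bond, cis to the isopropenyl group, which sets the future C4a and leaves the alkene at the future C5=C6 position.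

Step 4
Reactants: 9 2-[(1R,6S)-3-methyl-6-(prop-1-en-2-yl)cyclohex-2-en-1-yl]-N,N-dimethylacetamide; 10 methyllithium
Product: 11 1-[(1R,6S)-3-methyl-6-(prop-1-en-2-yl)cyclohex-2-en-1-yl]propan-2-one
Conditions: MeLi (1.3 equiv), THF, −78 → 0 °C; aq NH4Cl
Reagents that add atoms: none
Why: Acyl substitution of a tertiary amide by an organolithium; the lithium hemiaminal holds until work-up, so the ketone should not be attacked twice, and no stereocentre is touched.

Step 5
Reactants: 11 1-[(1R,6S)-3-methyl-6-(prop-1-en-2-yl)cyclohex-2-en-1-yl]propan-2-one; 12 (1-bromovinyl)trimethylsilane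
Product: 14 2-methyl-1-[(1R,6S)-3-methyl-6-(prop-1-en-2-yl)cyclohex-2-en-1-yl]-3-(trimethylsilyl)but-3-en-2-ol (both epimers at the carbinol carbon), via Grignard reagent 13 (not isolated)
Conditions: 12, Mg, THF, reflux; then 11, 0 °C → rt; aq NH4Cl
Reagents that add atoms: none
Why: Grignard 1,2-addition of the 1-silylvinyl reagent to the methyl ketone brings in C2, C1′ and the silyl group on C2 in one operation; the new carbinol centre is not controlled and is removed in step 6.

Step 6
Reactants: 14 2-methyl-1-[(1R,6S)-3-methyl-6-(prop-1-en-2-yl)cyclohex-2-en-1-yl]-3-(trimethylsilyl)but-3-en-2-ol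
Product: 16 {1-chloro-3-methyl-4-[(1R,6S)-3-methyl-6-(prop-1-en-2-yl)cyclohex-2-en-1-yl]but-2-en-2-yl}(trimethyl)silane (E/Z mixture), via chlorosulfite 15 (not isolated)
Conditions: SOCl2 (1.1 equiv), Et2O, 0 °C; cold aq NaHCO3
Reagents that add atoms: thionyl chloride, O=S(Cl)Cl
Why: SNi′ collapse of the tertiary allylic chlorosulfite delivers chloride to the unhindered CH2 terminus, the known behaviour of 1-(trimethylsilyl)vinyl carbinols, and gives the primary allylic chloride with the tetrasubstituted vinylsilane; the alkene geometry is not controlled and need not be, because C2 and C3 both end sp2.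

Step 7
Reactants: 16 {1-chloro-3-methyl-4-[(1R,6S)-3-methyl-6-(prop-1-en-2-yl)cyclohex-2-en-1-yl]but-2-en-2-yl}(trimethyl)silane
Product: 17 3-methyl-4-[(1R,6S)-3-methyl-6-(prop-1-en-2-yl)cyclohex-2-en-1-yl]-2-(trimethylsilyl)but-2-en-1-yl acetate (E/Z mixture)
Conditions: KOAc (3 equiv), DMF, rt → 40 °C
Reagents that add atoms: potassium acetate, CC(=O)[O-].[K+]
Why: SN2 displacement of the primary allylic chloride by acetate, which does not attack silicon and so should not eliminate the β-silyl chloride to an allene; the ester is a less ionisable spectator than the chloride for step 9.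

Step 8
Reactants: 17 3-methyl-4-[(1R,6S)-3-methyl-6-(prop-1-en-2-yl)cyclohex-2-en-1-yl]-2-(trimethylsilyl)but-2-en-1-yl acetate
Product: 19 4-[(1R,6S)-6-(2-hydroxypropan-2-yl)-3-methylcyclohex-2-en-1-yl]-3-methyl-2-(trimethylsilyl)but-2-en-1-yl acetate (E/Z mixture), via alkylmercury acetate 18 (not isolated)
Conditions: Hg(OAc)2 (1.0 equiv), THF/H2O, 0 °C → rt; then NaBH4, dilute aq NaOH, 0 °C
Reagents that add atoms: water, O
Why: Oxymercuration–demercuration (Markovnikov hydration) is fastest at the 1,1-disubstituted alkene, as in the hydration of limonene to α-terpineol, while the trisubstituted ring alkene and the crowded, ester-deactivated tetrasubstituted vinylsilane should stay.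

Step 9
Reactants: 19 4-[(1R,6S)-6-(2-hydroxypropan-2-yl)-3-methylcyclohex-2-en-1-yl]-3-methyl-2-(trimethylsilyl)but-2-en-1-yl acetate
Product: 20 [(4aR,8aS)-1,1,3,6-tetramethyl-1,4,4a,7,8,8a-hexahydronaphthalen-2-yl]methyl acetate
Conditions: SnCl4 (2.2 equiv), 2,6-di-tert-butyl-4-methylpyridine (0.3 equiv), CH2Cl2, −78 °C; Et3N, then aq NaHCO3, −78 °C → rt
Reagents that add atoms: none
Why: SnCl4 ionises the tertiary alcohol to the α-terpinyl-type cation at C1, which bonds to the silicon-bearing alkene carbon C2 of the arm (ipso attack) and leaves a C3 cation that is both tertiary and β to silicon; chloride then takes the trimethylsilyl group, so the alkene is re-formed at C2=C3 and nowhere else. The closest known reaction type is the vinylsilane-terminated cation–olefin cyclisation, applied here to a cyclogeranyl-type closure. Ring B closes in a 6-endo-trig mode, through a chair for the Z alkene (silyl group axial on C2 and aligned with the C3 orbital) and through a boat or after a ring flip for the E alkene, and both converge because C2 ends sp2. No stereocentre is formed: C4a and C8a are in place and cis, as fixed in step 3, which lets the tether reach C1. The step needs the new alkene at C2=C3 only and an untouched C5=C6 alkene: loss of silicon in place of a proton secures the first, and because no proton is set free and the hindered pyridine takes up adventitious acid the medium stays aprotic, which secures the second. Capture at C2 must also outrun hydride shift from C8a and proton loss from C1, for which the intramolecular alkene at −78 °C is relied on.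

Step 10
Reactants: 20 [(4aR,8aS)-1,1,3,6-tetramethyl-1,4,4a,7,8,8a-hexahydronaphthalen-2-yl]methyl acetate
Product: 21 [(4aR,8aS)-1,1,3,6-tetramethyl-1,4,4a,7,8,8a-hexahydronaphthalen-2-yl]methanol
Conditions: K2CO3, MeOH, rt
Reagents that add atoms: none
Why: Base-catalysed transesterification (methanolysis) of the primary acetate; nothing else in the molecule responds to carbonate in methanol.

Step 11
Reactants: 21 [(4aR,8aS)-1,1,3,6-tetramethyl-1,4,4a,7,8,8a-hexahydronaphthalen-2-yl]methanol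
Product: 22 {[(4aR,8aS)-1,1,3,6-tetramethyl-1,4,4a,7,8,8a-hexahydronaphthalen-2-yl]methyl}triphenylphosphonium bromide
Conditions: PPh3·HBr, CH2Cl2/MeOH, rt
Reagents that add atoms: triphenylphosphine hydrobromide, [PH+](c1ccccc1)(c1ccccc1)c1ccccc1.[Br-]
Why: SN1-type phosphonium salt formation: the allylic alcohol ionises and triphenylphosphine takes the unhindered primary terminus, as in the preparation of cyclogeranyl-type Wittig salts.

Step 12
Reactants: 23 (R)-2-methylglycidol, [(2R)-2-methyloxiran-2-yl]methanol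
Product: 24 [(2S)-2-methyloxiran-2-yl]methyl trifluoromethanesulfonate
Conditions: Tf2O, 2,6-lutidine, CH2Cl2, −78 °C; used at once
Reagents that add atoms: trifluoromethanesulfonic anhydride, O=S(=O)(OS(=O)(=O)C(F)(F)F)C(F)(F)F
Why: O-sulfonylation of the primary alcohol; the quaternary centre is untouched (the descriptor changes only by priority).

Step 13
Reactants: 24 [(2S)-2-methyloxiran-2-yl]methyl trifluoromethanesulfonate; 25 allylmagnesium bromide
Product: 26 (2R)-2-(but-3-en-1-yl)-2-methyloxirane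
Conditions: CuI (10 mol%), THF, −78 °C
Reagents that add atoms: none
Why: Copper-catalysed Grignard coupling by direct SN2 displacement of the far better leaving group, the triflate, so the oxirane and its stereocentre are not involved.

Step 14
Reactants: 26 (2R)-2-(but-3-en-1-yl)-2-methyloxirane
Product: 28 3-[(2R)-2-methyloxiran-2-yl]propanal, via ozonide 27 (not isolated)
Conditions: O3, CH2Cl2, −78 °C; then PPh3, −78 °C → rt
Reagents that add atoms: ozone, [O-][O+]=O
Why: Ozonolysis with reductive work-up cleaves the only alkene; the epoxide is inert to ozone.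

Step 15
Reactants: 28 3-[(2R)-2-methyloxiran-2-yl]propanal; 29 (R)-4-benzyl-3-propanoyl-1,3-oxazolidin-2-one
Product: 31 (4R)-4-benzyl-3-{(2R,3S)-3-hydroxy-2-methyl-5-[(2R)-2-methyloxiran-2-yl]pentanoyl}-1,3-oxazolidin-2-one, via boron enolate 30 (not isolated)
Conditions: Bu2BOTf, i-Pr2NEt, CH2Cl2, 0 °C; 28, −78 → 0 °C; pH 7 buffer, MeOH, 30% H2O2, 0 °C
Reagents that add atoms: none
Why: Evans syn-aldol: the Z boron enolate reacts through a Zimmerman–Traxler chair in which the auxiliary shields one face, which sets C6′ (3S here) and Cα (2R) together, independently of the remote epoxide.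

Step 16
Reactants: 31 (4R)-4-benzyl-3-{(2R,3S)-3-hydroxy-2-methyl-5-[(2R)-2-methyloxiran-2-yl]pentanoyl}-1,3-oxazolidin-2-one
Product: 32 (2S,3S)-2-methyl-5-[(2R)-2-methyloxiran-2-yl]pentane-1,3-diol
Conditions: NaBH4, THF/H2O, 0 °C → rt
Reagents that add atoms: none
Why: Reductive cleavage of the N-acyl oxazolidinone to the primary alcohol under conditions too mild to open the epoxide; no stereocentre changes.

Step 17
Reactants: 32 (2S,3S)-2-methyl-5-[(2R)-2-methyloxiran-2-yl]pentane-1,3-diol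
Product: 33 (2S,3S)-1-{[tert-butyl(diphenyl)silyl]oxy}-2-methyl-5-[(2R)-2-methyloxiran-2-yl]pentan-3-ol
Conditions: TBDPSCl (1.05 equiv), imidazole, CH2Cl2, 0 °C
Reagents that add atoms: tert-butyl(chloro)diphenylsilane, CC(C)(C)[Si](Cl)(c1ccccc1)c1ccccc1
Why: Silylation with a bulky chlorosilane selects the primary over the secondary hydroxyl.

Step 18
Reactants: 33 (2S,3S)-1-{[tert-butyl(diphenyl)silyl]oxy}-2-methyl-5-[(2R)-2-methyloxiran-2-yl]pentan-3-ol
Product: 34 (2S,3S)-1-{[tert-butyl(diphenyl)silyl]oxy}-2-methyl-5-[(2R)-2-methyloxiran-2-yl]pentan-3-yl methanesulfonate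
Conditions: MsCl, Et3N, CH2Cl2, −20 → 0 °C
Reagents that add atoms: methanesulfonyl chloride, CS(=O)(=O)Cl
Why: Mesylation of the secondary alcohol with retention; it also removes the hydroxyl that could open the epoxide under the acid of step 19.

Step 19
Reactants: 34 (2S,3S)-1-{[tert-butyl(diphenyl)silyl]oxy}-2-methyl-5-[(2R)-2-methyloxiran-2-yl]pentan-3-yl methanesulfonate
Product: 35 (2S,3S,6S)-1-{[tert-butyl(diphenyl)silyl]oxy}-6-hydroperoxy-7-hydroxy-2,6-dimethylheptan-3-yl methanesulfonate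
Conditions: H2O2 (anhydrous, in Et2O, excess), H3PMo12O40 (3 mol%), Et2O, rt
Reagents that add atoms: hydrogen peroxide, OO
Why: Phosphomolybdic-acid-catalysed perhydrolysis of the 2,2-disubstituted epoxide: H2O2 opens the activated oxirane at its tertiary carbon from the rear, so C3′ is set by inversion (R in 34, S in 35, the R centre of the target once C2′ is a methylene), and the primary carbon keeps the oxygen that becomes the aldehyde.

Step 20
Reactants: 35 (2S,3S,6S)-1-{[tert-butyl(diphenyl)silyl]oxy}-6-hydroperoxy-7-hydroxy-2,6-dimethylheptan-3-yl methanesulfonate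
Product: 36 [(3S,6R)-6-[(2S)-1-{[tert-butyl(diphenyl)silyl]oxy}propan-2-yl]-3-methyl-1,2-dioxan-3-yl]methanol
Conditions: KOtBu (1.0 equiv), 18-crown-6, toluene, 0 °C → rt
Reagents that add atoms: none
Why: Intramolecular SN2 displacement (6-exo-tet) of the secondary mesylate by the peroxide anion, which is both more acidic and more nucleophilic than the primary alcohol, closes the 1,2-dioxane and sets C6′ by inversion (S in 35, R in 36).

Step 21
Reactants: 36 [(3S,6R)-6-[(2S)-1-{[tert-butyl(diphenyl)silyl]oxy}propan-2-yl]-3-methyl-1,2-dioxan-3-yl]methanol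
Product: 37 (3S,6R)-6-[(2S)-1-{[tert-butyl(diphenyl)silyl]oxy}propan-2-yl]-3-methyl-1,2-dioxane-3-carbaldehyde
Conditions: Dess–Martin periodinane, NaHCO3, CH2Cl2, 0 °C → rt
Reagents that add atoms: none
Why: Dess–Martin oxidation of the primary alcohol is neutral and leaves the O–O bond; the aldehyde has a quaternary α-carbon and cannot epimerise.

Step 22
Reactants: 22 {[(4aR,8aS)-1,1,3,6-tetramethyl-1,4,4a,7,8,8a-hexahydronaphthalen-2-yl]methyl}triphenylphosphonium bromide; 37 (3S,6R)-6-[(2S)-1-{[tert-butyl(diphenyl)silyl]oxy}propan-2-yl]-3-methyl-1,2-dioxane-3-carbaldehyde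
Product: 39 tert-butyl({(2S)-2-[(3R,6S)-6-methyl-6-{(E)-2-[(4aR,8aS)-1,1,3,6-tetramethyl-1,4,4a,7,8,8a-hexahydronaphthalen-2-yl]ethenyl}-1,2-dioxan-3-yl]propyl}oxy)diphenylsilane (with its Z isomer), via phosphorus ylide 38 (not isolated)
Conditions: n-BuLi (1.0 equiv), THF, −78 → 0 °C; then 37, −78 → 0 °C
Reagents that add atoms: none
Why: Wittig olefination: the allylic ylide reacts at its unhindered α-carbon C1′ with the aldehyde faster than it could attack the dialkyl peroxide, which joins the two halves at C1′=C2′; the alkene geometry is irrelevant and no stereocentre is touched.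

Step 23
Reactants: 39 tert-butyl({(2S)-2-[(3R,6S)-6-methyl-6-{(E)-2-[(4aR,8aS)-1,1,3,6-tetramethyl-1,4,4a,7,8,8a-hexahydronaphthalen-2-yl]ethenyl}-1,2-dioxan-3-yl]propyl}oxy)diphenylsilane
Product: 40 tert-butyl({(2S)-2-[(3R,6R)-6-methyl-6-{2-[(4aR,8aS)-1,1,3,6-tetramethyl-1,4,4a,7,8,8a-hexahydronaphthalen-2-yl]ethyl}-1,2-dioxan-3-yl]propyl}oxy)diphenylsilane
Conditions: 2-nitrobenzenesulfonohydrazide (excess), Et3N, CH2Cl2, rt
Reagents that add atoms: none
Why: Diimide reduction transfers H2 in a concerted way to the 1,2-disubstituted alkene, is much slower at tri- and tetrasubstituted alkenes and does not cleave O–O bonds (the C3′ descriptor changes only by priority).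

Step 24
Reactants: 40 tert-butyl({(2S)-2-[(3R,6R)-6-methyl-6-{2-[(4aR,8aS)-1,1,3,6-tetramethyl-1,4,4a,7,8,8a-hexahydronaphthalen-2-yl]ethyl}-1,2-dioxan-3-yl]propyl}oxy)diphenylsilane
Product: 41 (2S)-2-[(3R,6R)-6-methyl-6-{2-[(4aR,8aS)-1,1,3,6-tetramethyl-1,4,4a,7,8,8a-hexahydronaphthalen-2-yl]ethyl}-1,2-dioxan-3-yl]propan-1-ol
Conditions: TBAF, AcOH (buffer), THF, rt
Reagents that add atoms: none
Why: Fluoride-induced desilylation; buffering keeps the medium from attacking the C6′–H next to the peroxide.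

Step 25
Reactants: 41 (2S)-2-[(3R,6R)-6-methyl-6-{2-[(4aR,8aS)-1,1,3,6-tetramethyl-1,4,4a,7,8,8a-hexahydronaphthalen-2-yl]ethyl}-1,2-dioxan-3-yl]propan-1-ol
Product: 42 (2R)-2-[(3R,6R)-6-methyl-6-{2-[(4aR,8aS)-1,1,3,6-tetramethyl-1,4,4a,7,8,8a-hexahydronaphthalen-2-yl]ethyl}-1,2-dioxan-3-yl]propanoic acid (CNP0122760.1)
Conditions: TEMPO (20 mol%), PhI(OAc)2 (2.2 equiv), MeCN/H2O (1:1), rt
Reagents that add atoms: water, O
Why: Oxoammonium (TEMPO) oxidation of the primary alcohol through the aldehyde hydrate to the acid under near-neutral conditions, so Cα, which lies β to the peroxide, should neither epimerise nor eliminate, and the two ring alkenes and the O–O bond are left.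

**Compound list**
1 | (S)-(−)-limonene | CC1=CC[C@@H](C(C)=C)CC1 | starting material
2 | (1R,2R,4S)-2-bromo-1-methyl-4-(prop-1-en-2-yl)cyclohexan-1-ol | C[C@@]1(O)CC[C@H](C(C)=C)C[C@H]1Br | intermediate
3 | (1R,2S,4S)-limonene 1,2-oxide (trans) | C[C@@]12CC[C@H](C(C)=C)C[C@@H]1O2 | intermediate
4 | (1R,2R,4S)-1-methyl-2-(phenylselanyl)-4-(prop-1-en-2-yl)cyclohexan-1-ol | C[C@@]1(O)CC[C@H](C(C)=C)C[C@H]1[Se]c1ccccc1 | intermediate
5 | selenoxide of 4 (both configurations at selenium) | C[C@@]1(O)CC[C@H](C(C)=C)C[C@H]1[Se](=O)c1ccccc1 | intermediate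
6 | (1R,4S)-1-methyl-4-(prop-1-en-2-yl)cyclohex-2-en-1-ol | C[C@@]1(O)CC[C@H](C(C)=C)C=C1 | intermediate
7 | N,N-dimethylacetamide dimethyl acetal | COC(C)(OC)N(C)C | starting material
8 | 1-(dimethylamino)vinyl ether of 6 (ketene N,O-acetal) | C=C(N(C)C)O[C@]1(C)CC[C@H](C(C)=C)C=C1 | intermediate
9 | 2-[(1R,6S)-3-methyl-6-(prop-1-en-2-yl)cyclohex-2-en-1-yl]-N,N-dimethylacetamide | CC1=C[C@@H](CC(=O)N(C)C)[C@@H](C(C)=C)CC1 | intermediate
10 | methyllithium | [Li]C | starting material
11 | 1-[(1R,6S)-3-methyl-6-(prop-1-en-2-yl)cyclohex-2-en-1-yl]propan-2-one | CC1=C[C@@H](CC(C)=O)[C@@H](C(C)=C)CC1 | intermediate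
12 | (1-bromovinyl)trimethylsilane | C=C(Br)[Si](C)(C)C | starting material
13 | bromo[1-(trimethylsilyl)ethenyl]magnesium | C=C([Mg]Br)[Si](C)(C)C | intermediate
14 | 2-methyl-1-[(1R,6S)-3-methyl-6-(prop-1-en-2-yl)cyclohex-2-en-1-yl]-3-(trimethylsilyl)but-3-en-2-ol (both epimers at the carbinol carbon) | CC1=C[C@@H](CC(C)(O)C(=C)[Si](C)(C)C)[C@@H](C(C)=C)CC1 | intermediate
15 | chlorosulfite ester of 14 | CC1=C[C@@H](CC(C)(OS(=O)Cl)C(=C)[Si](C)(C)C)[C@@H](C(C)=C)CC1 | intermediate
16 | {1-chloro-3-methyl-4-[(1R,6S)-3-methyl-6-(prop-1-en-2-yl)cyclohex-2-en-1-yl]but-2-en-2-yl}(trimethyl)silane (E/Z mixture) | CC1=C[C@@H](CC(C)=C(CCl)[Si](C)(C)C)[C@@H](C(C)=C)CC1 | intermediate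
17 | 3-methyl-4-[(1R,6S)-3-methyl-6-(prop-1-en-2-yl)cyclohex-2-en-1-yl]-2-(trimethylsilyl)but-2-en-1-yl acetate (E/Z mixture) | CC1=C[C@@H](CC(C)=C(COC(C)=O)[Si](C)(C)C)[C@@H](C(C)=C)CC1 | intermediate
18 | acetoxymercurio adduct of 17 (tertiary alcohol with CH2HgOAc, both epimers at that carbon) | CC1=C[C@@H](CC(C)=C(COC(C)=O)[Si](C)(C)C)[C@@H](C(C)(O)C[Hg]OC(C)=O)CC1 | intermediate
19 | 4-[(1R,6S)-6-(2-hydroxypropan-2-yl)-3-methylcyclohex-2-en-1-yl]-3-methyl-2-(trimethylsilyl)but-2-en-1-yl acetate (E/Z mixture) | CC1=C[C@@H](CC(C)=C(COC(C)=O)[Si](C)(C)C)[C@@H](C(C)(C)O)CC1 | intermediate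
20 | [(4aR,8aS)-1,1,3,6-tetramethyl-1,4,4a,7,8,8a-hexahydronaphthalen-2-yl]methyl acetate | CC1=C[C@H]2CC(C)=C(COC(C)=O)C(C)(C)[C@H]2CC1 | intermediate
21 | [(4aR,8aS)-1,1,3,6-tetramethyl-1,4,4a,7,8,8a-hexahydronaphthalen-2-yl]methanol | CC1=C[C@H]2CC(C)=C(CO)C(C)(C)[C@H]2CC1 | intermediate
22 | {[(4aR,8aS)-1,1,3,6-tetramethyl-1,4,4a,7,8,8a-hexahydronaphthalen-2-yl]methyl}triphenylphosphonium bromide | CC1=C[C@H]2CC(C)=C(C[P+](c3ccccc3)(c3ccccc3)c3ccccc3)C(C)(C)[C@H]2CC1.[Br-] | intermediate
23 | (R)-2-methylglycidol, [(2R)-2-methyloxiran-2-yl]methanol | C[C@@]1(CO)CO1 | starting material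
24 | [(2S)-2-methyloxiran-2-yl]methyl trifluoromethanesulfonate | C[C@@]1(COS(=O)(=O)C(F)(F)F)CO1 | intermediate
25 | allylmagnesium bromide | C=CC[Mg]Br | starting material
26 | (2R)-2-(but-3-en-1-yl)-2-methyloxirane | C[C@@]1(CCC=C)CO1 | intermediate
27 | 3-{2-[(2R)-2-methyloxiran-2-yl]ethyl}-1,2,4-trioxolane (both epimers) | C[C@@]1(CCC2OCOO2)CO1 | intermediate
28 | 3-[(2R)-2-methyloxiran-2-yl]propanal | C[C@@]1(CCC=O)CO1 | intermediate
29 | (R)-4-benzyl-3-propanoyl-1,3-oxazolidin-2-one | CCC(=O)N1[C@H](Cc2ccccc2)COC1=O | starting material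
30 | dibutylboron (Z)-enolate of 29 | C/C=C(\OB(CCCC)CCCC)N1[C@H](Cc2ccccc2)COC1=O | intermediate
31 | (4R)-4-benzyl-3-{(2R,3S)-3-hydroxy-2-methyl-5-[(2R)-2-methyloxiran-2-yl]pentanoyl}-1,3-oxazolidin-2-one | C[C@@]1(CC[C@H](O)[C@@H](C)C(=O)N2[C@H](Cc3ccccc3)COC2=O)CO1 | intermediate
32 | (2S,3S)-2-methyl-5-[(2R)-2-methyloxiran-2-yl]pentane-1,3-diol | C[C@@]1(CC[C@H](O)[C@@H](C)CO)CO1 | intermediate
33 | (2S,3S)-1-{[tert-butyl(diphenyl)silyl]oxy}-2-methyl-5-[(2R)-2-methyloxiran-2-yl]pentan-3-ol | C[C@@]1(CC[C@H](O)[C@@H](C)CO[Si](c2ccccc2)(c2ccccc2)C(C)(C)C)CO1 | intermediate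
34 | (2S,3S)-1-{[tert-butyl(diphenyl)silyl]oxy}-2-methyl-5-[(2R)-2-methyloxiran-2-yl]pentan-3-yl methanesulfonate | C[C@@]1(CC[C@H](OS(C)(=O)=O)[C@@H](C)CO[Si](c2ccccc2)(c2ccccc2)C(C)(C)C)CO1 | intermediate
35 | (2S,3S,6S)-1-{[tert-butyl(diphenyl)silyl]oxy}-6-hydroperoxy-7-hydroxy-2,6-dimethylheptan-3-yl methanesulfonate | OC[C@@](C)(OO)CC[C@H](OS(C)(=O)=O)[C@@H](C)CO[Si](c1ccccc1)(c1ccccc1)C(C)(C)C | intermediate
36 | [(3S,6R)-6-[(2S)-1-{[tert-butyl(diphenyl)silyl]oxy}propan-2-yl]-3-methyl-1,2-dioxan-3-yl]methanol | OC[C@]1(C)CC[C@H]([C@@H](C)CO[Si](c2ccccc2)(c2ccccc2)C(C)(C)C)OO1 | intermediate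
37 | (3S,6R)-6-[(2S)-1-{[tert-butyl(diphenyl)silyl]oxy}propan-2-yl]-3-methyl-1,2-dioxane-3-carbaldehyde | O=C[C@]1(C)CC[C@H]([C@@H](C)CO[Si](c2ccccc2)(c2ccccc2)C(C)(C)C)OO1 | intermediate
38 | {[(4aR,8aS)-1,1,3,6-tetramethyl-1,4,4a,7,8,8a-hexahydronaphthalen-2-yl]methylidene}triphenylphosphorane | CC1=C[C@H]2CC(C)=C(C=P(c3ccccc3)(c3ccccc3)c3ccccc3)C(C)(C)[C@H]2CC1 | intermediate
39 | tert-butyl({(2S)-2-[(3R,6S)-6-methyl-6-{(E)-2-[(4aR,8aS)-1,1,3,6-tetramethyl-1,4,4a,7,8,8a-hexahydronaphthalen-2-yl]ethenyl}-1,2-dioxan-3-yl]propyl}oxy)diphenylsilane (E shown, Z isomer accompanies) | CC1=C[C@H]2CC(C)=C(/C=C/[C@]3(C)CC[C@H]([C@@H](C)CO[Si](c4ccccc4)(c4ccccc4)C(C)(C)C)OO3)C(C)(C)[C@H]2CC1 | intermediate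
40 | tert-butyl({(2S)-2-[(3R,6R)-6-methyl-6-{2-[(4aR,8aS)-1,1,3,6-tetramethyl-1,4,4a,7,8,8a-hexahydronaphthalen-2-yl]ethyl}-1,2-dioxan-3-yl]propyl}oxy)diphenylsilane | CC1=C[C@H]2CC(C)=C(CC[C@]3(C)CC[C@H]([C@@H](C)CO[Si](c4ccccc4)(c4ccccc4)C(C)(C)C)OO3)C(C)(C)[C@H]2CC1 | intermediate
41 | (2S)-2-[(3R,6R)-6-methyl-6-{2-[(4aR,8aS)-1,1,3,6-tetramethyl-1,4,4a,7,8,8a-hexahydronaphthalen-2-yl]ethyl}-1,2-dioxan-3-yl]propan-1-ol | CC1=C[C@H]2CC(C)=C(CC[C@]3(C)CC[C@H]([C@@H](C)CO)OO3)C(C)(C)[C@H]2CC1 | intermediate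
42 | (2R)-2-[(3R,6R)-6-methyl-6-{2-[(4aR,8aS)-1,1,3,6-tetramethyl-1,4,4a,7,8,8a-hexahydronaphthalen-2-yl]ethyl}-1,2-dioxan-3-yl]propanoic acid (CNP0122760.1) | CC1=C[C@H]2CC(C)=C(CC[C@]3(C)CC[C@H]([C@@H](C)C(=O)O)OO3)C(C)(C)[C@H]2CC1 | target

**Step count and risks**

Total steps: 25. Longest linear sequence: 15 steps (steps 1 to 11, then 22 to 25); the dioxane branch (steps 12 to 21) has 10 steps and joins at step 22.

Steps most likely to fail:

Step 9 (key step). The C1 cation has to bond to a fully substituted, silicon-bearing carbon next to the gem-dimethyl group, so bond formation may be slow enough for proton loss from C1, hydride shift from C8a or ionisation of the allylic acetate to take over. For the E alkene the silyl group is not aligned in a chair closure and a proton may leave in its place. The fallback gives up the silyl group, lets a proton leave without selectivity and then gathers the alkene isomers through a conjugated aldehyde; it sets out from ketone 11 and replaces steps 5 to 10. Vinylmagnesium bromide (THF, 0 °C) and acetylation of the alkoxide in the same flask (Ac2O, DMAP) give 2-methyl-1-[(1R,6S)-3-methyl-6-(prop-1-en-2-yl)cyclohex-2-en-1-yl]but-3-en-2-yl acetate F1. PdCl2(MeCN)2 (5 mol%, THF, rt), a divalent palladium catalyst for the [3,3] shift of allylic acetates, moves the ester to the primary terminus and gives 3-methyl-4-[(1R,6S)-3-methyl-6-(prop-1-en-2-yl)cyclohex-2-en-1-yl]but-2-en-1-yl acetate F2. Oxymercuration–demercuration under the conditions of step 8 gives 4-[(1R,6S)-6-(2-hydroxypropan-2-yl)-3-methylcyclohex-2-en-1-yl]-3-methylbut-2-en-1-yl acetate F3. SnCl4 (CH2Cl2, −78 °C, Et3N quench) closes ring B at the now unhindered C2, and the C3 cation loses a proton in three directions. Acetate 20 should therefore be accompanied by its C3=C4 isomer (1,1,3,6-tetramethyl-1,2,4a,7,8,8a-hexahydronaphthalen-2-yl)methyl acetate F4 and its exocyclic isomer (1,1,6-trimethyl-3-methylidene-1,2,3,4,4a,7,8,8a-octahydronaphthalen-2-yl)methyl acetate F5. Methanolysis (K2CO3, MeOH) gives 21 together with (1,1,3,6-tetramethyl-1,2,4a,7,8,8a-hexahydronaphthalen-2-yl)methanol F6 and (1,1,6-trimethyl-3-methylidene-1,2,3,4,4a,7,8,8a-octahydronaphthalen-2-yl)methanol F7. Dess–Martin periodinane (NaHCO3, CH2Cl2) oxidises the mixture to 1,1,3,6-tetramethyl-1,2,4a,7,8,8a-hexahydronaphthalene-2-carbaldehyde F8, 1,1,6-trimethyl-3-methylidene-1,2,3,4,4a,7,8,8a-octahydronaphthalene-2-carbaldehyde F9 and (4aR,8aS)-1,1,3,6-tetramethyl-1,4,4a,7,8,8a-hexahydronaphthalene-2-carbaldehyde F10. DBU (CH2Cl2, rt) then moves the alkenes of F8 and F9 into conjugation through the dienolate, so that all material ends as F10, while the isolated ring-A alkene cannot move without acid. Luche reduction (NaBH4, CeCl3·7H2O, MeOH, 0 °C) gives alcohol 21, where the route is rejoined at step 11.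

Step 6. The HCl set free with the chlorosulfite may add to the isopropenyl or ring alkene, the tertiary allylic cation may be captured by a ring alkene, or the chlorosulfite may eliminate to a diene before chloride is delivered. The fallback replaces the SNi′ reaction by an acid-free oxo-rhenium [3,3] transposition; it sets out from carbinol 14 and replaces steps 6 and 7. Ph3SiOReO3 (2 mol%) with N,O-bis(trimethylsilyl)acetamide in Et2O at 0 °C shifts the hydroxyl reversibly through the perrhenate ester. Only the primary alcohol is silylated, which drains the equilibrium and gives trimethyl({3-methyl-4-[(1R,6S)-3-methyl-6-(prop-1-en-2-yl)cyclohex-2-en-1-yl]-2-(trimethylsilyl)but-2-en-1-yl}oxy)silane F11. K2CO3 in MeOH cleaves the O–Si bond and gives 3-methyl-4-[(1R,6S)-3-methyl-6-(prop-1-en-2-yl)cyclohex-2-en-1-yl]-2-(trimethylsilyl)but-2-en-1-ol F12. Acetylation (Ac2O, pyridine, DMAP) gives acetate 17, where the route is rejoined at step 8.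

Step 19. The tertiary C–O bond may ionise before the peroxide attacks (erosion of configuration at C3′), or H2O2 may open the epoxide at the primary carbon. The fallback reverses the order of the two C–O bond formations; it sets out from mesylate 34 and replaces steps 19 and 20. The mesylate is first displaced by hydroperoxide anion (50% H2O2, KOH, MeOH/THF, 0 °C → rt; intermolecular SN2 with inversion at C6′) to give tert-butyl({(2S,3R)-3-hydroperoxy-2-methyl-5-[(2R)-2-methyloxiran-2-yl]pentyl}oxy)diphenylsilane F13. Camphorsulfonic acid (catalytic, CH2Cl2, 0 °C) then lets the tethered hydroperoxide open the epoxide at its tertiary carbon in a 6-exo mode, from the rear because of the tether. This gives 36 directly, where the route is rejoined at step 21.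

Further compounds
F1 | step 9 | 2-methyl-1-[(1R,6S)-3-methyl-6-(prop-1-en-2-yl)cyclohex-2-en-1-yl]but-3-en-2-yl acetate (both epimers at the carbinol carbon) | CC1=C[C@@H](CC(C)(OC(C)=O)C=C)[C@@H](C(C)=C)CC1
F2 | step 9 | 3-methyl-4-[(1R,6S)-3-methyl-6-(prop-1-en-2-yl)cyclohex-2-en-1-yl]but-2-en-1-yl acetate (E shown, Z isomer accompanies) | CC1=C[C@@H](C/C(C)=C/COC(C)=O)[C@@H](C(C)=C)CC1
F3 | step 9 | 4-[(1R,6S)-6-(2-hydroxypropan-2-yl)-3-methylcyclohex-2-en-1-yl]-3-methylbut-2-en-1-yl acetate (E shown, Z isomer accompanies) | CC1=C[C@@H](C/C(C)=C/COC(C)=O)[C@@H](C(C)(C)O)CC1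
F4 | step 9 | (1,1,3,6-tetramethyl-1,2,4a,7,8,8a-hexahydronaphthalen-2-yl)methyl acetate (ring fusion as in 20, both C2 epimers) | CC1=C[C@H]2C=C(C)C(COC(C)=O)C(C)(C)[C@H]2CC1
F5 | step 9 | (1,1,6-trimethyl-3-methylidene-1,2,3,4,4a,7,8,8a-octahydronaphthalen-2-yl)methyl acetate (ring fusion as in 20, both C2 epimers) | CC1=C[C@H]2CC(=C)C(COC(C)=O)C(C)(C)[C@H]2CC1
F6 | step 9 | (1,1,3,6-tetramethyl-1,2,4a,7,8,8a-hexahydronaphthalen-2-yl)methanol (ring fusion as in 21, both C2 epimers) | CC1=C[C@H]2C=C(C)C(CO)C(C)(C)[C@H]2CC1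
F7 | step 9 | (1,1,6-trimethyl-3-methylidene-1,2,3,4,4a,7,8,8a-octahydronaphthalen-2-yl)methanol (ring fusion as in 21, both C2 epimers) | CC1=C[C@H]2CC(=C)C(CO)C(C)(C)[C@H]2CC1
F8 | step 9 | 1,1,3,6-tetramethyl-1,2,4a,7,8,8a-hexahydronaphthalene-2-carbaldehyde (both C2 epimers) | CC1=C[C@H]2C=C(C)C(C=O)C(C)(C)[C@H]2CC1
F9 | step 9 | 1,1,6-trimethyl-3-methylidene-1,2,3,4,4a,7,8,8a-octahydronaphthalene-2-carbaldehyde (both C2 epimers) | CC1=C[C@H]2CC(=C)C(C=O)C(C)(C)[C@H]2CC1
F10 | step 9 | (4aR,8aS)-1,1,3,6-tetramethyl-1,4,4a,7,8,8a-hexahydronaphthalene-2-carbaldehyde | CC1=C[C@H]2CC(C)=C(C=O)C(C)(C)[C@H]2CC1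
F11 | step 6 | trimethyl({3-methyl-4-[(1R,6S)-3-methyl-6-(prop-1-en-2-yl)cyclohex-2-en-1-yl]-2-(trimethylsilyl)but-2-en-1-yl}oxy)silane (E/Z mixture) | CC1=C[C@@H](CC(C)=C(CO[Si](C)(C)C)[Si](C)(C)C)[C@@H](C(C)=C)CC1
F12 | step 6 | 3-methyl-4-[(1R,6S)-3-methyl-6-(prop-1-en-2-yl)cyclohex-2-en-1-yl]-2-(trimethylsilyl)but-2-en-1-ol (E/Z mixture) | CC1=C[C@@H](CC(C)=C(CO)[Si](C)(C)C)[C@@H](C(C)=C)CC1
F13 | step 19 | tert-butyl({(2S,3R)-3-hydroperoxy-2-methyl-5-[(2R)-2-methyloxiran-2-yl]pentyl}oxy)diphenylsilane | C[C@@]1(CC[C@@H](OO)[C@@H](C)CO[Si](c2ccccc2)(c2ccccc2)C(C)(C)C)CO1
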